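**Retrosynthetic overview**

1. Germacranolide numbering is used: C1 (furanone C=O), C2, C3 (furanone C–O), C4(=C15H2), C5 (OH), C6 (O-angeloyl), C7, C8 (lactone CH–O), C9, C10 (CH3 = C14), C11(=C13H2), C12 (lactone C=O). Target 28 ⇐ 27 ⇐ 24 ⇐ 23 (desilylation, Yamaguchi angeloylation, MOM cleavage).
2. 23 ⇐ allenyl aldehyde 22 + CO: one Ru3(CO)12-catalysed [2+2+1] cyclocarbonylation (hetero-Pauson–Khand) forms C7–C8, C11–C12 and C12–O. It closes the ten-membered carbocycle and the α-methylene-γ-lactone together and sets C7 and C8 from C6.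
3. Enabling feature: the lactone ring (C7, C8, O, C12, C11) with its exocyclic C11=C13 is the sum of the C8 aldehyde, the C7=C11 bond of a terminal allene and CO. The planar furan-3(2H)-one ring (O, C3, C2, C1, C10) already ties C10 to C3, so only the short C9–C8 arm and the C4–C7 arm must meet.
4. 22 ⇐ 21 ⇐ 20: furanone by gold-catalysed 5-endo-dig cyclisation of the hydroxy ynone made from the lithium acetylide of 17 and lactone 4; (R)-citramalic acid 1 supplies C10.
5. 17 ⇐ 16 ⇐ 13: C5 and C6 from one Brown (Z)-γ-alkoxyallylboration of 2-bromoacrolein 9; allene by dibromocarbene addition/MeLi; alkyne by Negishi coupling. Ring order: furanone, then carbocycle and lactone together.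

Key step: step 13

Assumption: (+)-Ipc2BOMe is the reagent made from (−)-α-pinene, and its allyl reagents are taken to add to the Re face of aldehydes.

**Route**

Step 1
Reactants: 1 (R)-citramalic acid
Product: 2 2-[(4R)-2,2,4-trimethyl-5-oxo-1,3-dioxolan-4-yl]acetic acid
Conditions: 2,2-dimethoxypropane, TsOH·H2O (cat.), rt
Reagents that add atoms: 2,2-dimethoxypropane, COC(C)(C)OC
Why: Acid-catalysed acetal exchange ties the tertiary hydroxyl and the adjacent carboxyl into a five-membered dioxolanone, which differentiates the two carboxyl groups without touching the bought C10 stereocentre.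

Step 2
Reactants: 2 2-[(4R)-2,2,4-trimethyl-5-oxo-1,3-dioxolan-4-yl]acetic acid
Product: 4 (3R)-3-hydroxy-3-methyloxolan-2-one, via hydroxy dioxolanone 3 (not isolated)
Conditions: BH3·THF, THF, 0 °C → rt; then TsOH·H2O (cat.), CH2Cl2, rt
Reagents that add atoms: none
Why: Borane reduces the free carboxylic acid chemoselectively beside the dioxolanone ester, and acid then drives translactonisation to the five-membered lactone with loss of acetone; the quaternary centre is not involved.

Step 3
Reactants: 5 allyl alcohol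
Product: 6 3-(methoxymethoxy)prop-1-ene
Conditions: MOMCl, i-Pr2NEt, CH2Cl2, 0 °C → rt
Reagents that add atoms: chloromethyl methyl ether, COCCl
Why: Standard O-alkylation of a primary alcohol with an α-chloro ether (MOM protection) gives the substrate for α-oxyallyl metalation.

Step 4
Reactants: 7 acrolein
Product: 9 2-bromoacrolein, via 2,3-dibromopropanal 8 (not isolated)
Conditions: Br2, CH2Cl2, −78 °C; then Et3N, −78 → 0 °C
Reagents that add atoms: bromine, BrBr
Why: Bromine addition to the enal followed by E1cB dehydrobromination of the α,β-dibromo aldehyde is the usual preparation of 2-bromoacrolein.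

Step 5
Reactants: 6 3-(methoxymethoxy)prop-1-ene; 9 2-bromoacrolein
Product: 13 (3R,4S)-2-bromo-4-(methoxymethoxy)hexa-1,5-dien-3-ol, via allyllithium 10 (not isolated), via allylborane 11 (not isolated), via borinate 12 (not isolated)
Conditions: 6, s-BuLi, THF, −78 °C; (+)-Ipc2BOMe; BF3·OEt2; 9, −78 °C; then NaOH, H2O2, 0 °C → rt
Reagents that add atoms: none
Why: Brown (Z)-γ-alkoxyallylboration through a chair six-membered transition state, in which the Z geometry gives the syn C5/C6 pair and the isopinocampheyl groups from (−)-α-pinene direct the allyl unit to the Re face of the aldehyde, should set (3R,4S) with the two oxygens already differentiated.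

Step 6
Reactants: 13 (3R,4S)-2-bromo-4-(methoxymethoxy)hexa-1,5-dien-3-ol
Product: 14 tert-butyl{[(3R,4S)-2-bromo-4-(methoxymethoxy)hexa-1,5-dien-3-yl]oxy}dimethylsilane
Conditions: TBSOTf, 2,6-lutidine, CH2Cl2, −78 → 0 °C
Reagents that add atoms: tert-butyldimethylsilyl triflate, CC(C)(C)[Si](C)(C)OS(=O)(=O)C(F)(F)F
Why: Silylation of the hindered secondary alcohol with the silyl triflate and a hindered pyridine base gives the TBS ether that protects O5 to the end; the MOM acetal survives at low temperature.

Step 7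
Reactants: 14 TBS ether
Product: 15 tert-butyl{[(1S,2R)-3-bromo-1-(2,2-dibromocyclopropyl)-1-(methoxymethoxy)but-3-en-2-yl]oxy}dimethylsilane (both epimers at the cyclopropane CH)
Conditions: CHBr3, 50% aq NaOH, BnEt3NCl (cat.), CH2Cl2, 0 °C → rt
Reagents that add atoms: bromoform, BrC(Br)Br
Why: Phase-transfer dibromocarbene [2+1] cycloaddition should take the monosubstituted alkene, because the other terminal alkene carries bromine on the double bond and is much less nucleophilic; the new cyclopropane centre is lost in step 8.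

Step 8
Reactants: 15 dibromocyclopropane
Product: 16 tert-butyl{[(3R,4S)-2-bromo-4-(methoxymethoxy)hepta-1,5,6-trien-3-yl]oxy}dimethylsilane
Conditions: MeLi, Et2O, −78 °C
Reagents that add atoms: none
Why: Bromine–lithium exchange gives the cyclopropylidene carbenoid, which opens to the terminal allene (Doering–LaFlamme/Skattebøl allene synthesis), while MeLi at −78 °C does not exchange the vinyl bromide.

Step 9
Reactants: 16 bromo allene
Product: 17 tert-butyl{[(4S,5S)-5-(methoxymethoxy)-3-methylideneocta-6,7-dien-1-yn-4-yl]oxy}dimethylsilane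
Conditions: HC≡CMgBr, ZnBr2, THF, 0 °C; then 16, Pd(PPh3)4 (5 mol %), THF, rt → 45 °C
Reagents that add atoms: ethynylmagnesium bromide, C#C[Mg]Br
Why: Negishi coupling of the alkenyl bromide with ethynylzinc bromide gives the terminal 1,3-enyne directly without a silyl group on the alkyne, and transmetalation should outrun any reaction of the allene with the alkenylpalladium intermediate.

Step 10
Reactants: 17 enyne allene; 4 (3R)-3-hydroxy-3-methyloxolan-2-one
Product: 20 (3R,8S,9S)-8-[(tert-butyldimethylsilyl)oxy]-1,3-dihydroxy-9-(methoxymethoxy)-3-methyl-7-methylidenedodeca-10,11-dien-5-yn-4-one, via lithium acetylide 18 (not isolated), via lithium alkoxide 19 (not isolated)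
Conditions: 17, n-BuLi, THF, −78 °C; then 19 [from 4 and LiN(SiMe3)2, THF, −78 °C], −78 → −30 °C; aq NH4Cl
Reagents that add atoms: none
Why: Addition of a lithium acetylide to a γ-lactone stops at the chelated tetrahedral intermediate and gives the ynone and the primary alcohol on work-up, the tertiary hydroxyl being masked in situ as its lithium alkoxide.

Step 11
Reactants: 20 hydroxy ynone
Product: 21 (2R)-5-[(3S,4S)-3-[(tert-butyldimethylsilyl)oxy]-4-(methoxymethoxy)hepta-1,5,6-trien-2-yl]-2-(2-hydroxyethyl)-2-methylfuran-3(2H)-one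
Conditions: (Ph3P)AuNTf2 (2 mol %), toluene, rt
Reagents that add atoms: none
Why: Gold-catalysed 5-endo-dig addition of the tertiary hydroxyl to the activated ynone (intramolecular hydroalkoxylation) gives the furan-3(2H)-one, the ynone being the only π-system with a hydroxyl in reach.

Step 12
Reactants: 21 furanone alcohol
Product: 22 2-[(2R)-5-{(3S,4S)-3-[(tert-butyldimethylsilyl)oxy]-4-(methoxymethoxy)hepta-1,5,6-trien-2-yl}-2-methyl-3-oxo-2,3-dihydrofuran-2-yl]acetaldehyde
Conditions: Dess–Martin periodinane, NaHCO3, CH2Cl2, 0 °C → rt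
Reagents that add atoms: none
Why: Dess–Martin oxidation of the primary alcohol under buffered, non-basic conditions gives the aldehyde without β-elimination of the furanone oxygen.

Step 13
Reactants: 22 allenyl aldehyde
Product: 23 (5S,6S,7R,8S,10R)-5-[(tert-butyldimethylsilyl)oxy]-6-(methoxymethoxy)-1-oxo-3,10-epoxygermacra-2,4(15),11(13)-trien-12,8-olide
Conditions: Ru3(CO)12 (10 mol %), CO (10 atm), 1,4-dioxane (0.003 M, slow addition of 22), 120 °C
Reagents that add atoms: carbon monoxide, [C-]#[O+]
Why: Proposed new method: zerovalent ruthenium carbonyl fragments from Ru3(CO)12 bind the aldehyde C=O and the internal C7=C11 π-bond of the allene, oxidative cyclisation gives a 2-oxaruthenacyclopentane with the C11=C13 methylene exocyclic (C7–C8 bond), CO inserts into the Ru–C11 bond (C11–C12 bond) and C–O reductive elimination releases the lactone and the catalyst; the closest known reaction is the Ru3(CO)12-catalysed (or Mo(CO)6-mediated) hetero-Pauson–Khand cyclocarbonylation of allenyl aldehydes to bicyclic α-methylene-γ-butyrolactones, known for five- and six-membered carbocycles and extended here to a ten-membered one. The ten-membered carbocycle closes by attack of C7 on the exocyclic aldehyde carbon (exo mode, templated on the metal), and the γ-lactone closes by the [2+2+1] carbonylative annulation that ends with acyl–oxygen reductive elimination. C7 is controlled by C6: the metal and C8 should add to the allene face anti to the allylic C6–OMOM bond, with C6–H over the cumulene and the C5 chain turned outward toward the aldehyde, which corresponds to the 6,7-relationship of the target. C8 is controlled in the metallacycle: the two arms of the forming ring (C6 on C7, C9 on C8) should take the trans, pseudo-diequatorial positions, which is the trans-fused lactone. The step needs chemoselectivity for the aldehyde over the furanone carbonyl and for the internal over the terminal allene π-bond: the vinylogous-ester carbonyl is deactivated and cannot reach the allene across the planar furanone, and the internal π-bond is the electron-poorer one (allylic oxygen) and gives the smaller ring, as in the known small-ring cases. High dilution and CO pressure are used to suppress oligomerisation and decarbonylation of the aldehyde.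

Step 14
Reactants: 23 protected macrolactone
Product: 24 (5S,6S,7S,8S,10R)-5-[(tert-butyldimethylsilyl)oxy]-6-hydroxy-1-oxo-3,10-epoxygermacra-2,4(15),11(13)-trien-12,8-olide (same spatial arrangement as 23; the C7 descriptor changes only through the priority rules)
Conditions: Me2BBr, CH2Cl2, −78 °C; then NaHCO3, THF/H2O
Reagents that add atoms: none
Why: Me2BBr cleaves methoxymethyl acetals at −78 °C through the boron-activated oxocarbenium ion and should leave the silyl ether, the lactone and the vinylogous ester untouched.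

Step 15
Reactants: 24 C6 alcohol; 25 angelic acid
Product: 27 (5S,6S,7R,8S,10R)-6-angeloyloxy-5-[(tert-butyldimethylsilyl)oxy]-1-oxo-3,10-epoxygermacra-2,4(15),11(13)-trien-12,8-olide, via angelic 2,4,6-trichlorobenzoic anhydride 26 (not isolated)
Conditions: 25, 2,4,6-trichlorobenzoyl chloride, Et3N, toluene, rt; then 24, 80 °C
Reagents that add atoms: none
Why: Yamaguchi esterification through the mixed anhydride without a nucleophilic catalyst is the usual way to acylate hindered secondary alcohols with angelic acid without Z to E isomerisation.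

Step 16
Reactants: 27 silyl ether
Product: 28 CNP0120053.1, (5S,6S,7R,8S,10R)-6-angeloyloxy-5-hydroxy-1-oxo-3,10-epoxygermacra-2,4(15),11(13)-trien-12,8-olide
Conditions: HF·pyridine, pyridine, THF, 0 °C → rt
Reagents that add atoms: none
Why: Buffered HF·pyridine removes the secondary TBS ether under mildly acidic conditions, which avoids acyl migration from O6 to O5 and conjugate addition to the methylene lactone.

**Compound list**

1 | (R)-citramalic acid, (2R)-2-hydroxy-2-methylbutanedioic acid | O[C@](C)(CC(=O)O)C(=O)O | starting material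
2 | 2-[(4R)-2,2,4-trimethyl-5-oxo-1,3-dioxolan-4-yl]acetic acid | CC1(C)OC(=O)[C@@](C)(CC(=O)O)O1 | intermediate
3 | (5R)-5-(2-hydroxyethyl)-2,2,5-trimethyl-1,3-dioxolan-4-one | CC1(C)OC(=O)[C@@](C)(CCO)O1 | intermediate
4 | (3R)-3-hydroxy-3-methyloxolan-2-one | O[C@]1(C)CCOC1=O | intermediate
5 | allyl alcohol | C=CCO | starting material
6 | 3-(methoxymethoxy)prop-1-ene | C=CCOCOC | intermediate
7 | acrolein | C=CC=O | starting material
8 | 2,3-dibromopropanal (racemic) | BrCC(Br)C=O | intermediate
9 | 2-bromoacrolein | C=C(Br)C=O | intermediate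
10 | (Z)-3-(methoxymethoxy)allyllithium | [Li]C/C=C\OCOC | intermediate
11 | [(Z)-3-(methoxymethoxy)allyl]diisopinocampheylborane (isopinocampheyl groups from (−)-α-pinene) | COCO/C=C\CB([C@H]1C[C@H]2C[C@@H]([C@@H]1C)C2(C)C)[C@H]1C[C@H]2C[C@@H]([C@@H]1C)C2(C)C | intermediate
12 | (3R,4S)-2-bromo-4-(methoxymethoxy)hexa-1,5-dien-3-yl diisopinocampheylborinate | C=C(Br)[C@H](OB([C@H]1C[C@H]2C[C@@H]([C@@H]1C)C2(C)C)[C@H]1C[C@H]2C[C@@H]([C@@H]1C)C2(C)C)[C@@H](OCOC)C=C | intermediate
13 | (3R,4S)-2-bromo-4-(methoxymethoxy)hexa-1,5-dien-3-ol | C=C(Br)[C@H](O)[C@@H](OCOC)C=C | intermediate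
14 | tert-butyl{[(3R,4S)-2-bromo-4-(methoxymethoxy)hexa-1,5-dien-3-yl]oxy}dimethylsilane | C=C(Br)[C@H](O[Si](C)(C)C(C)(C)C)[C@@H](OCOC)C=C | intermediate
15 | tert-butyl{[(1S,2R)-3-bromo-1-(2,2-dibromocyclopropyl)-1-(methoxymethoxy)but-3-en-2-yl]oxy}dimethylsilane (both epimers at the cyclopropane CH) | C=C(Br)[C@H](O[Si](C)(C)C(C)(C)C)[C@@H](OCOC)C1CC1(Br)Br | intermediate
16 | tert-butyl{[(3R,4S)-2-bromo-4-(methoxymethoxy)hepta-1,5,6-trien-3-yl]oxy}dimethylsilane | C=C(Br)[C@H](O[Si](C)(C)C(C)(C)C)[C@@H](OCOC)C=C=C | intermediate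
17 | tert-butyl{[(4S,5S)-5-(methoxymethoxy)-3-methylideneocta-6,7-dien-1-yn-4-yl]oxy}dimethylsilane | C#CC(=C)[C@H](O[Si](C)(C)C(C)(C)C)[C@@H](OCOC)C=C=C | intermediate
18 | lithium acetylide of 17 | [Li]C#CC(=C)[C@H](O[Si](C)(C)C(C)(C)C)[C@@H](OCOC)C=C=C | intermediate
19 | lithium (3R)-3-methyl-2-oxooxolan-3-olate | [Li]O[C@]1(C)CCOC1=O | intermediate
20 | (3R,8S,9S)-8-[(tert-butyldimethylsilyl)oxy]-1,3-dihydroxy-9-(methoxymethoxy)-3-methyl-7-methylidenedodeca-10,11-dien-5-yn-4-one | OCC[C@@](C)(O)C(=O)C#CC(=C)[C@H](O[Si](C)(C)C(C)(C)C)[C@@H](OCOC)C=C=C | intermediate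
21 | (2R)-5-[(3S,4S)-3-[(tert-butyldimethylsilyl)oxy]-4-(methoxymethoxy)hepta-1,5,6-trien-2-yl]-2-(2-hydroxyethyl)-2-methylfuran-3(2H)-one | OCC[C@@]1(C)OC(=CC1=O)C(=C)[C@H](O[Si](C)(C)C(C)(C)C)[C@@H](OCOC)C=C=C | intermediate
22 | 2-[(2R)-5-{(3S,4S)-3-[(tert-butyldimethylsilyl)oxy]-4-(methoxymethoxy)hepta-1,5,6-trien-2-yl}-2-methyl-3-oxo-2,3-dihydrofuran-2-yl]acetaldehyde | O=CC[C@@]1(C)OC(=CC1=O)C(=C)[C@H](O[Si](C)(C)C(C)(C)C)[C@@H](OCOC)C=C=C | intermediate
23 | (5S,6S,7R,8S,10R)-5-[(tert-butyldimethylsilyl)oxy]-6-(methoxymethoxy)-1-oxo-3,10-epoxygermacra-2,4(15),11(13)-trien-12,8-olide | C=C1C(=O)O[C@H]2C[C@@]3(C)OC(=CC3=O)C(=C)[C@H](O[Si](C)(C)C(C)(C)C)[C@@H](OCOC)[C@H]12 | intermediate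
24 | (5S,6S,7S,8S,10R)-5-[(tert-butyldimethylsilyl)oxy]-6-hydroxy-1-oxo-3,10-epoxygermacra-2,4(15),11(13)-trien-12,8-olide | C=C1C(=O)O[C@H]2C[C@@]3(C)OC(=CC3=O)C(=C)[C@H](O[Si](C)(C)C(C)(C)C)[C@@H](O)[C@H]12 | intermediate
25 | angelic acid, (2Z)-2-methylbut-2-enoic acid | C/C=C(/C)C(=O)O | starting material
26 | (2Z)-2-methylbut-2-enoic 2,4,6-trichlorobenzoic anhydride | C/C=C(/C)C(=O)OC(=O)c1c(Cl)cc(Cl)cc1Cl | intermediate
27 | (5S,6S,7R,8S,10R)-6-angeloyloxy-5-[(tert-butyldimethylsilyl)oxy]-1-oxo-3,10-epoxygermacra-2,4(15),11(13)-trien-12,8-olide | C=C1C(=O)O[C@H]2C[C@@]3(C)OC(=CC3=O)C(=C)[C@H](O[Si](C)(C)C(C)(C)C)[C@@H](OC(=O)/C(C)=C\C)[C@H]12 | intermediate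
28 | CNP0120053.1, (5S,6S,7R,8S,10R)-6-angeloyloxy-5-hydroxy-1-oxo-3,10-epoxygermacra-2,4(15),11(13)-trien-12,8-olide | C=C1C(=O)O[C@H]2C[C@@]3(C)OC(=CC3=O)C(=C)[C@H](O)[C@@H](OC(=O)/C(C)=C\C)[C@H]12 | target

**Totals**

Total step count: 16. Longest linear sequence: 13 steps (step 3 or step 4, then steps 5 to 16).

**Steps most likely to fail**

1. Step 13 (Proposed new method). Oligomerisation or isomerisation of the allene, or decarbonylation of the aldehyde, may outrun closure of the ten-membered ring, and facial selection at C7/C8 may be poor. The fallback uses known reactions and makes the two bonds one after the other; it sets out from 22 and comes back at 23. Pd(PPh3)4-catalysed addition of Me3SnSnMe3 to the allene (THF, 65 °C) should give the allyl/vinyl bis(trimethylstannane) aldehyde F1 (alkene geometry not controlled). BF3·OEt2 (CH2Cl2, −78 °C, high dilution) then closes the ten-membered ring by intramolecular allylstannane–aldehyde addition through C7 and gives the macrocyclic 2-stannyl homoallylic alcohol F2. I2 (CH2Cl2, 0 °C) converts the vinylstannane into the macrocyclic vinyl iodide F3. Carbonylative lactonisation of this 2-iodo homoallylic alcohol (Pd(PPh3)4, CO 1 atm, Et3N, THF, 50 °C) gives 23. The C7/C8 configuration then rests on the open transition state of the stannane addition.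

2. Step 7 (with its follow-up, step 8). The carbene may not discriminate between the two terminal alkenes, and in step 8 the carbenoid may insert into a C–H bond next to oxygen instead of opening to the allene. The fallback avoids carbenes; it sets out from 14 and comes back at 16. Ozonolysis of the terminal vinyl group (O3, CH2Cl2/MeOH, −78 °C, indicator end point; then PPh3) should give the α-alkoxy aldehyde F4, the 2-bromoalkene being far less reactive to ozone. Ohira–Bestmann homologation (dimethyl (1-diazo-2-oxopropyl)phosphonate, K2CO3, MeOH, 0 °C) gives the terminal alkyne F5. Crabbé homologation (paraformaldehyde, CuI, Cy2NH, dioxane, reflux) gives allene 16.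

3. Step 15. The Z-alkene may isomerise to the tiglate during acylation, or the hindered C6 hydroxyl (between the silyl ether and the ring fusion) may not be acylated. The fallback builds the Z-alkene on the molecule; it sets out from 24 and comes back at 27. Esterification with 2-[bis(2,2,2-trifluoroethoxy)phosphoryl]propanoic acid (DCC, DMAP cat., CH2Cl2) should give the phosphonate ester F6 (both epimers at the phosphonate α-carbon). Still–Gennari olefination with acetaldehyde (KN(SiMe3)2, 18-crown-6, THF, −78 °C) gives the Z-trisubstituted alkene of 27.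

**Further compounds**

F1 | step 13 | 2-[(2R)-5-{(3S,4S)-3-[(tert-butyldimethylsilyl)oxy]-4-(methoxymethoxy)-6,7-bis(trimethylstannyl)hepta-1,5-dien-2-yl}-2-methyl-3-oxo-2,3-dihydrofuran-2-yl]acetaldehyde | O=CC[C@@]1(C)OC(=CC1=O)C(=C)[C@H](O[Si](C)(C)C(C)(C)C)[C@@H](OCOC)C=C(C[Sn](C)(C)C)[Sn](C)(C)C
F2 | step 13 | 5-O-TBS-6-O-MOM-8-hydroxy-1-oxo-11-(trimethylstannyl)-3,10-epoxy-12-norgermacra-2,4(15),11(13)-triene (configuration as in 23) | C=C([Sn](C)(C)C)[C@@H]1[C@@H](O)C[C@@]2(C)OC(=CC2=O)C(=C)[C@H](O[Si](C)(C)C(C)(C)C)[C@H]1OCOC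
F3 | step 13 | 5-O-TBS-6-O-MOM-8-hydroxy-11-iodo-1-oxo-3,10-epoxy-12-norgermacra-2,4(15),11(13)-triene (configuration as in 23) | C=C(I)[C@@H]1[C@@H](O)C[C@@]2(C)OC(=CC2=O)C(=C)[C@H](O[Si](C)(C)C(C)(C)C)[C@H]1OCOC
F4 | step 7 | (2R,3R)-4-bromo-3-[(tert-butyldimethylsilyl)oxy]-2-(methoxymethoxy)pent-4-enal | C=C(Br)[C@H](O[Si](C)(C)C(C)(C)C)[C@@H](OCOC)C=O
F5 | step 7 | tert-butyl{[(3R,4S)-2-bromo-4-(methoxymethoxy)hex-1-en-5-yn-3-yl]oxy}dimethylsilane | C=C(Br)[C@H](O[Si](C)(C)C(C)(C)C)[C@@H](OCOC)C#C
F6 | step 15 | 6-O-{2-[bis(2,2,2-trifluoroethoxy)phosphoryl]propanoyl} derivative of 24 | C=C1C(=O)O[C@H]2C[C@@]3(C)OC(=CC3=O)C(=C)[C@H](O[Si](C)(C)C(C)(C)C)[C@@H](OC(=O)C(C)P(=O)(OCC(F)(F)F)OCC(F)(F)F)[C@H]12
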